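## Analysis of the target

Target 19 is a hexacyclic bis-indole. A 2-methyl-tetrahydro-β-carboline (benzene ring A, five-membered ring B, piperidine ring C; locants C1, N2, C3, C4, C4a, C4b–C8a, N9, C9a) is fused at its former indole 2,3-bond through a dihydrofuran (ring D: O, C4a, C9a, C4′, C5′) to the benzene ring E of a 7′-methoxygramine (pyrrole ring F; primed indole locants); "core" below means this hexacyclic ring system. Ring D is a benzofuro[3,2-b]indoline: the ether oxygen sits on C4a (the former indole C3) and the aryl carbon C4′ on C9a (the former indole C2, an α-tertiary amine carbon), the reverse of the pairing that the innate polarity of an indole gives with an electrophilic phenol equivalent. The only stereocentres, C4a (S) and C9a (R), are adjacent, fully substituted and shared by rings B, C and D; the three rings can only be cis-fused on the C4a–C9a bond, so ring D enforces the relative configuration and only the absolute configuration has to be controlled. Ring E is pentasubstituted, and its neighbouring atoms C4′ (bonded to C9a) and C5′ (bonded to the ring-D oxygen), next to the ring-fusion atom C3a′, are the feature on which the route is built: with the O–C4a–C9a–N9 unit of ring D they are the retron of a 4,5-indolyne that takes up an oxygen nucleophile at C5′ and a carbon electrophile at C4′ in one operation. Sensitive groups are the gramine unit (loss of dimethylamine through a 3-methyleneindolenine), two oxidisable N–H heterocycles, the basic and nucleophilic N2, and the tertiary benzylic aryl ether at C4a, which can ionise in strong acid. The synthesis is hard because two hindered bonds (C9a–C4′ and C4a–O) must be made against normal indole reactivity, at two contiguous quaternary centres, as one enantiomer, without a long sequence spent on two different indoles.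

## Retrosynthetic reasoning

**19 ⇒ 18 (C3′–CH2 bond).** The gramine side chain is the most fragile unit and a nucleophilic tertiary amine, so it is cut first and made last. The forward step is a Mannich reaction at C3′ of 18, the most nucleophilic carbon of the molecule; it must win over N9–H and the indoline ring.

**18 ⇒ 17 ⇒ 16 (two functional-group changes).** The N2-methyl group is traced back to the methyl carbamate of 17, the N1′–H to the SEM group of 16 (SEM = 2-(trimethylsilyl)ethoxymethyl). A free tertiary N2 would add to an aryne and be N-oxidised, so it travels as a carbamate whose carbon becomes the methyl group. N1′–H is more acidic than the carbinol that has to be deprotonated in the key step, so it must be masked by a group inert to alkoxide, fluoride and organolithium reagents.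

**16 ⇒ 12 + 14 (key disconnection: C5′–O and C4′–C9a).** Cutting both bonds opens ring D. The eastern half becomes the α-hydroxy imine 12 (O–C4a–C9a=N9: oxygen nucleophile next to a carbon electrophile). The western half becomes the 4,5-indolyne 14 (electrophile at C5′, then aryl anion at C4′), released from silyl triflate 9. This cut removes ring D, the C9a stereocentre and the substitution problem of ring E at once, and its polarity matches the "wrong-way" pairing of the target. The forward reaction has to deliver oxygen to C5′ regioselectively and close ring D on the imine before the aryl anion is quenched.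

**12 ⇒ 11 ⇒ 10 (C4a–O bond).** Hydroxyindolenine 12 carries the single stereocentre from which the second is relayed. It comes from enantioselective oxygen transfer to the indole 2,3-bond of carbamate 11, itself the N-acylation product of commercial 10.

**9 ⇒ 6 ⇒ 5 ⇒ 4 ⇒ 3 ⇒ 2 ⇒ 1 (aryne precursor).** The ortho-silyl triflate 9 is traced to ortho-bromophenol 6 through O-silylation, bromine–lithium exchange and retro-Brook migration (7, 8). Directed metalation of a C5′ carbamate was not chosen, because the position between the two oxygens (C6′) would be metalated. The indole 4 comes from nitroarene 3 by a Bartoli reaction, in which the methoxy group is the required ortho substituent. The bromine is placed at the benzene stage (1 → 2), where the regiochemistry is unambiguous.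

## Alternatives that were turned down

**Alternative 1:** (textbook) Disconnection of C1–C9a and C4a–O by a Pictet–Spengler cascade.
- Forward key step: the biaryl tryptamine 2-[2-(5-hydroxy-7-methoxy-1H-indol-4-yl)-1H-indol-3-yl]-N-methylethanamine A1 reacts with formaldehyde and acid. The iminium is attacked by indole C4a, the aminomethyl carbon shifts to C9a, and the C4a cation is captured by the C5′ hydroxyl.
- Turned down because every intermediate of the cationic manifold is planar or configurationally labile, so a single enantiomer needs a removable auxiliary or a resolution.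
- A1 itself demands a hindered C9a–C4′ biaryl coupling between two separately built and protected indoles, one fully substituted. That precursor costs more steps than the whole present route to 16.

**Alternative 2:** (biomimetic) Disconnection of the same two ring-D bonds by oxidative phenol–indole coupling.
- Forward key step: 7-methoxy-1H-indol-5-ol A2 is coupled with carbamate 11 using PhI(OAc)2.
- Turned down because the nucleophilic carbon of the indole is C4a and the oxidised phenol is electrophilic at C4′. The innate pairing is therefore C4a–C4′ and O–C9a, the isomeric fusion; reversing it requires acyl or sulfonyl groups on N9 that must be put on and taken off.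
- A2 contains a second, more oxidisable pyrrole ring, and two planar achiral partners offer no handle for absolute configuration without an auxiliary.

**Alternative 3:** Disconnection of ring F (N1′–C2′ and C3′–C3a′) at the end.
- Forward key step: a Bartoli reaction of vinylmagnesium bromide with the nitroarene core A3, followed by the same endgame.
- Turned down because it leaves the real problem untouched: ring D and both stereocentres would still need a separate solution on a simpler arene.
- It places a low-yielding reaction with three equivalents of Grignard reagent after the stereocentres are made, next to a carbamate and N9–H.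
- It gives up the fused pyrrole ring as the element that directs the aryne addition.

Key step: step 9

Assumption: the (+)-enantiomer of the oxaziridine is taken to deliver the (4aS) carbinol 12; if the sense of induction on this substrate proves opposite, the commercial (−)-enantiomer is used with no other change.

## Route

**Step 1**
Reactants: 1 3-methoxy-4-nitrophenol
Product: 2 2-bromo-5-methoxy-4-nitrophenol
Conditions: NBS (1.0 equiv), MeCN, 0 °C → rt
Reagents that add atoms: N-bromosuccinimide, O=C1CCC(=O)N1Br
Why: Electrophilic aromatic bromination; the position ortho to OH and para to OMe is the most activated and least hindered site (the other ortho position lies between OH and OMe), so bromine should end where C4′ will be.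

**Step 2**
Reactants: 2 2-bromo-5-methoxy-4-nitrophenol
Product: 3 (2-bromo-5-methoxy-4-nitrophenoxy)triisopropylsilane
Conditions: TIPSCl, imidazole, DMF, rt
Reagents that add atoms: chlorotriisopropylsilane, CC(C)[Si](Cl)(C(C)C)C(C)C
Why: Standard O-silylation; the bulky silyl ether masks the acidic nitrophenol, which would otherwise consume the Grignard reagent and deactivate the nitro group as its phenoxide.

**Step 3**
Reactants: 3 (2-bromo-5-methoxy-4-nitrophenoxy)triisopropylsilane
Product: 4 4-bromo-7-methoxy-5-(triisopropylsilyloxy)-1H-indole
Conditions: CH2=CHMgBr (3.5 equiv), THF, −45 °C; aq NH4Cl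
Reagents that add atoms: vinylmagnesium bromide, C=C[Mg]Br
Why: Bartoli indole synthesis; the ortho methoxy group is the ortho substituent this reaction needs, and the [3,3]-sigmatropic shift can only go to the free ortho carbon between NO2 and C–Br. Bromine therefore ends at C4, the silyloxy group at C5 and the methoxy group at C7 without ambiguity.

**Step 4**
Reactants: 4 4-bromo-7-methoxy-5-(triisopropylsilyloxy)-1H-indole
Product: 5 4-bromo-7-methoxy-5-(triisopropylsilyloxy)-1-{[2-(trimethylsilyl)ethoxy]methyl}-1H-indole
Conditions: NaH, THF, 0 °C; SEMCl, 0 °C → rt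
Reagents that add atoms: 2-(trimethylsilyl)ethoxymethyl chloride, C[Si](C)(C)CCOCCl
Why: N-alkylation of the indolide; SEM is inert to n-BuLi at −78 °C, to fluoride at rt and to alkoxide, whereas a free N–H would quench the alkoxide of the key step and an N-acyl group could be transferred to it.

**Step 5**
Reactants: 5 4-bromo-7-methoxy-5-(triisopropylsilyloxy)-1-{[2-(trimethylsilyl)ethoxy]methyl}-1H-indole
Product: 6 4-bromo-7-methoxy-1-{[2-(trimethylsilyl)ethoxy]methyl}-1H-indol-5-ol
Conditions: TBAF, THF, 0 °C
Reagents that add atoms: none
Why: Fluoride cleavage of the aryl silyl ether; the N-SEM group needs far more forcing fluoride conditions and the aryl bromide is untouched.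

**Step 6**
Reactants: 6 4-bromo-7-methoxy-1-{[2-(trimethylsilyl)ethoxy]methyl}-1H-indol-5-ol
Product: 9 7-methoxy-1-{[2-(trimethylsilyl)ethoxy]methyl}-4-(trimethylsilyl)-1H-indol-5-yl trifluoromethanesulfonate, via aryl trimethylsilyl ether 7 (not isolated), via lithium 4-silylindol-5-olate 8 (not isolated)
Conditions: HMDS, THF, 65 °C, then evaporation; n-BuLi, THF, −78 °C; PhNTf2, −78 °C → rt
Reagents that add atoms: hexamethyldisilazane, C[Si](C)(C)N[Si](C)(C)C; N-phenylbis(trifluoromethanesulfonimide), O=S(=O)(N(c1ccccc1)S(=O)(=O)C(F)(F)F)C(F)(F)F
Why: Standard preparation of an ortho-silylaryl triflate from an ortho-bromophenol: O-silylation, bromine–lithium exchange with 1,3-O→C silyl shift (retro-Brook rearrangement, driven by phenoxide formation) and O-triflation. Exchange at −78 °C is faster than deprotonation at C2′.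

**Step 7**
Reactants: 10 2,3,4,9-tetrahydro-1H-pyrido[3,4-b]indole (tryptoline)
Product: 11 methyl 1,3,4,9-tetrahydro-2H-pyrido[3,4-b]indole-2-carboxylate
Conditions: ClCO2Me, Et3N, CH2Cl2, 0 °C
Reagents that add atoms: methyl chloroformate, COC(=O)Cl
Why: N-acylation of the secondary amine; the carbamate removes the nucleophilicity of N2 (needed in steps 8 and 9) and is the latent N-methyl group.

**Step 8**
Reactants: 11 methyl 1,3,4,9-tetrahydro-2H-pyrido[3,4-b]indole-2-carboxylate
Product: 12 methyl (4aS)-4a-hydroxy-1,3,4,4a-tetrahydro-2H-pyrido[3,4-b]indole-2-carboxylate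
Conditions: (+)-[(8,8-dichlorocamphoryl)sulfonyl]oxaziridine (1.2 equiv), CH2Cl2, 0 °C → rt
Reagents that add atoms: (+)-[(8,8-dichlorocamphoryl)sulfonyl]oxaziridine, CC1(C)[C@@H]2CC[C@]13CS(=O)(=O)N4O[C@@]34C2(Cl)Cl
Why: Electrophilic oxygen transfer to the indole C4a=C9a bond and opening of the indole epoxide by the N9 lone pair give the 3-hydroxyindolenine, a known enantioselective oxidation of 2,3-disubstituted indoles with this reagent class. C4a is set by reagent control (the camphor framework differentiates the two faces of the planar indole), and the carbamate nitrogen is not oxidised.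

**Step 9**
Reactants: 12 methyl (4aS)-4a-hydroxy-1,3,4,4a-tetrahydro-2H-pyrido[3,4-b]indole-2-carboxylate, 9 7-methoxy-1-{[2-(trimethylsilyl)ethoxy]methyl}-4-(trimethylsilyl)-1H-indol-5-yl trifluoromethanesulfonate
Product: 16 (4aS,9aR)-N2-(methoxycarbonyl)-N1′-SEM-7′-methoxy core, via sodium alkoxide 13 (not isolated), via 4,5-indolyne 14 (not isolated), via C4′ aryl anion 15 (not isolated)
Conditions: 12 (1.5 equiv), NaH, 15-crown-5, THF, 0 °C; then 9, Bu4N[Ph3SiF2] (TBAT), THF, −20 °C → rt; aq NH4Cl
Reagents that add atoms: none
Why: Proposed new method: alkoxide 13 adds through oxygen to C5′ of indolyne 14 (released from 9 by fluoride), the C4′ aryl anion 15 so formed adds to the neighbouring C9a=N9 bond, and aqueous work-up protonates the resulting anilide to give the N9–H of 16. The closest known reaction types are aryne annulations in which a heteroatom nucleophile adds to the aryne and the aryl anion is trapped by a pendant C=O or C=N group (formal insertion of the aryne into a three-atom unit) and Parham-type additions of aryllithiums to imines; a tertiary α-hydroxy imine has not been used in this role. Ring D closes in the 5-exo-trig mode (C4′ attacks C9a, N9 lies outside the new ring). C4a is not touched and keeps the (S) configuration of 12, and C9a is set by substrate control, since the aryl anion tethered through the C4a oxygen can reach only the imine face syn to that oxygen, which gives the cis-fused (4aS,9aR) product. The step needs O-attack at C5′ and not at C4′: in a 4,5-indolyne the fused pyrrole ring beside C4′ pinches the internal angle at C4′, so C5′ is the flatter, more electrophilic terminus and the developing negative charge goes to C4′, and the peri C3′–H beside C4′ adds a steric bias against a tertiary alkoxide there. The atom beside C5′ is only C6′–H; the methoxy group sits one position further away at C7′, too remote to reverse this preference. Chemoselectivity rests on the carbamate (N2 cannot add to the aryne), on the anionic oxygen outrunning the neutral imine nitrogen, on an excess of 13 (the hindered product anilide does not compete for 14) and on aprotic THF (cyclisation of 15 outruns protonation). Working at or below room temperature should keep the α-iminol rearrangement of 13 to a pseudoindoxyl slow.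

**Step 10**
Reactants: 16 (4aS,9aR)-N2-(methoxycarbonyl)-N1′-SEM-7′-methoxy core
Product: 17 (4aS,9aR)-N2-(methoxycarbonyl)-7′-methoxy core (N1′–H, C3′–H)
Conditions: TBAF, H2NCH2CH2NH2, DMF, 80 °C
Reagents that add atoms: none
Why: Fluoride-induced fragmentation of the SEM group; ethylenediamine scavenges the formaldehyde released so that it cannot aminomethylate the indole or indoline. The methyl carbamate, the aryl ethers and both stereocentres are inert.

**Step 11**
Reactants: 17 (4aS,9aR)-N2-(methoxycarbonyl)-7′-methoxy core
Product: 18 (4aS,9aR)-N2-methyl-7′-methoxy core (3′-unsubstituted target)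
Conditions: LiAlH4, THF, 65 °C; aqueous NaOH work-up
Reagents that add atoms: none
Why: Hydride reduction of a carbamate to an N-methyl amine: the carbonyl carbon becomes the N2-methyl group and methoxide is lost. The aryl ethers, the N–H groups and the quaternary stereocentres are unaffected.

**Step 12**
Reactants: 18 (4aS,9aR)-N2-methyl-7′-methoxy core
Product: 19 (4aS,9aR)-3′-[(dimethylamino)methyl]-N2-methyl-7′-methoxy core (target)
Conditions: 37% aq CH2O, 40% aq Me2NH, AcOH, 0 °C → rt
Reagents that add atoms: formaldehyde, C=O; dimethylamine, CNC
Why: Mannich reaction (gramine synthesis) at C3′, the enamine carbon activated by N1′ and the C5′/C7′ oxygens. Aminomethylation of the hindered N9–H gives only a reversible aminal in acetic acid, so the C3′ product should accumulate, and mild acid at rt leaves the gramine and the C4a ether intact.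

## Compound list

1 | 3-methoxy-4-nitrophenol | COc1cc(O)ccc1[N+](=O)[O-] | starting material
2 | 2-bromo-5-methoxy-4-nitrophenol | COc1cc(O)c(Br)cc1[N+](=O)[O-] | intermediate
3 | (2-bromo-5-methoxy-4-nitrophenoxy)triisopropylsilane | COc1cc(O[Si](C(C)C)(C(C)C)C(C)C)c(Br)cc1[N+](=O)[O-] | intermediate
4 | 4-bromo-7-methoxy-5-(triisopropylsilyloxy)-1H-indole | COc1cc(O[Si](C(C)C)(C(C)C)C(C)C)c(Br)c2cc[nH]c12 | intermediate
5 | 4-bromo-7-methoxy-5-(triisopropylsilyloxy)-1-{[2-(trimethylsilyl)ethoxy]methyl}-1H-indole | COc1cc(O[Si](C(C)C)(C(C)C)C(C)C)c(Br)c2ccn(COCC[Si](C)(C)C)c12 | intermediate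
6 | 4-bromo-7-methoxy-1-{[2-(trimethylsilyl)ethoxy]methyl}-1H-indol-5-ol | COc1cc(O)c(Br)c2ccn(COCC[Si](C)(C)C)c12 | intermediate
7 | 4-bromo-7-methoxy-1-{[2-(trimethylsilyl)ethoxy]methyl}-5-(trimethylsilyloxy)-1H-indole | COc1cc(O[Si](C)(C)C)c(Br)c2ccn(COCC[Si](C)(C)C)c12 | intermediate (not isolated)
8 | lithium 7-methoxy-1-{[2-(trimethylsilyl)ethoxy]methyl}-4-(trimethylsilyl)-1H-indol-5-olate | COc1cc([O-])c([Si](C)(C)C)c2ccn(COCC[Si](C)(C)C)c12.[Li+] | intermediate (not isolated)
9 | 7-methoxy-1-{[2-(trimethylsilyl)ethoxy]methyl}-4-(trimethylsilyl)-1H-indol-5-yl trifluoromethanesulfonate | COc1cc(OS(=O)(=O)C(F)(F)F)c([Si](C)(C)C)c2ccn(COCC[Si](C)(C)C)c12 | intermediate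
10 | 2,3,4,9-tetrahydro-1H-pyrido[3,4-b]indole (tryptoline) | c1ccc2c(c1)c1CCNCc1[nH]2 | starting material
11 | methyl 1,3,4,9-tetrahydro-2H-pyrido[3,4-b]indole-2-carboxylate | COC(=O)N1CCc2c(C1)[nH]c1ccccc21 | intermediate
12 | methyl (4aS)-4a-hydroxy-1,3,4,4a-tetrahydro-2H-pyrido[3,4-b]indole-2-carboxylate | COC(=O)N1CC[C@]2(O)c3ccccc3N=C2C1 | intermediate
13 | sodium alkoxide of 12 | COC(=O)N1CC[C@]2([O-])c3ccccc3N=C2C1.[Na+] | intermediate (not isolated)
14 | 7-methoxy-1-{[2-(trimethylsilyl)ethoxy]methyl}-4,5-didehydro-1H-indole (4,5-indolyne) | COC1=CC#CC2=C1N(COCC[Si](C)(C)C)C=C2 | intermediate (not isolated)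
15 | sodium salt of the C4′ carbanion of methyl (4aS)-4a-[(7-methoxy-1-SEM-indol-5-yl)oxy]-1,3,4,4a-tetrahydro-2H-pyrido[3,4-b]indole-2-carboxylate | COC(=O)N1CC[C@]2(Oc3cc(OC)c4n(COCC[Si](C)(C)C)ccc4[c-]3)c3ccccc3N=C2C1.[Na+] | intermediate (not isolated)
16 | (4aS,9aR)-N2-(methoxycarbonyl)-N1′-SEM-7′-methoxy core (O links C4a to C5′; C9a bonded to C4′; N9–H; C3′–H) | COc1cc2c(c3ccn(COCC[Si](C)(C)C)c13)[C@@]13CN(C(=O)OC)CC[C@]1(O2)c1ccccc1N3 | intermediate
17 | (4aS,9aR)-N2-(methoxycarbonyl)-7′-methoxy core (N1′–H, N9–H, C3′–H) | COc1cc2c(c3cc[nH]c13)[C@@]13CN(C(=O)OC)CC[C@]1(O2)c1ccccc1N3 | intermediate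
18 | (4aS,9aR)-N2-methyl-7′-methoxy core (3′-unsubstituted target) | COc1cc2c(c3cc[nH]c13)[C@@]13CN(C)CC[C@]1(O2)c1ccccc1N3 | intermediate
19 | (4aS,9aR)-3′-[(dimethylamino)methyl]-N2-methyl-7′-methoxy core | COc1cc2c(c3c(CN(C)C)c[nH]c13)[C@@]13CN(C)CC[C@]1(O2)c1ccccc1N3 | target

## Step count and least certain steps

Total step count: 12 (six to silyl triflate 9, two to hydroxyindolenine 12, four from their union). Longest linear sequence: 10 steps (1 → 19 through steps 1–6 and 9–12).

**Step 9 (key step, proposed new method).** Most likely failures:
- α-iminol rearrangement of alkoxide 13 before the aryne is released;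
- erosion of regioselectivity in the alkoxide addition (attack at C4′);
- protonation of aryl anion 15 before ring closure;
- attack of 13 at the triflate sulfur of 9.

**Step 8.** Facial discrimination may be poor, because the two substituents of the indole 2,3-bond are both ring CH2 groups. Acid-induced rearrangement of the hydroxyindolenine to an oxindole is a second risk.

Fallback, setting out from 10 and returning at 18. Tryptoline 10 is acylated with (1R,2S,5R)-menthyl chloroformate to the menthyl carbamate F1. Achiral oxidation (dimethyldioxirane, acetone, −78 °C) gives both C4a epimers, which are now diastereomers and are separated by crystallisation or chromatography to give the (4aS)-hydroxyindolenine menthyl carbamate F2. F2 is taken through the conditions of step 9 (annulated menthyl carbamate F3) and step 10 (its N1′–H analogue F4). The LiAlH4 reduction of step 11 turns the menthyl carbamate into the same N-methyl group, so the auxiliary leaves as menthol at no extra step and 18 is reached.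

**Step 12.** Aminomethylation may compete at N9, at the position para to N9 or at C6′, and the peri substituent at C4′ slows attack at C3′.

Fallback, setting out from 18 and returning at 19. Vilsmeier–Haack formylation (POCl3, DMF, 0 °C; aqueous NaOH) gives the 3′-carbaldehyde F5; the chloroiminium ion is a weaker, more selective electrophile, and an N9 formamidinium ion is hydrolysed on work-up. Reductive amination (Me2NH, NaBH(OAc)3, AcOH, 1,2-dichloroethane) then gives 19.

**Step 3.** Conversion may be low, because the [3,3] shift has to reach a carbon flanked by bromine and the nitroarene is electron-rich; reduction to the aniline would then dominate.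

Fallback, setting out from 3 and returning at 4. Fe and NH4Cl in EtOH/H2O reduce 3 to the aniline F6. N-Iodosuccinimide iodinates the only free position ortho to the amino group, giving the ortho-iodoaniline F7. Suzuki coupling at the C–I bond with (E)-2-(2-ethoxyvinyl)-4,4,5,5-tetramethyl-1,3,2-dioxaborolane (Pd(PPh3)4, zerovalent palladium; K2CO3, dioxane/H2O, 80 °C) gives the ortho-(2-ethoxyvinyl)aniline F8. Warm acetic acid closes the pyrrole ring with loss of ethanol to give 4.

## Further compounds

F1 | step 8 | (1R,2S,5R)-menthyl 1,3,4,9-tetrahydro-2H-pyrido[3,4-b]indole-2-carboxylate | CC(C)[C@@H]1CC[C@@H](C)C[C@H]1OC(=O)N1CCc2c(C1)[nH]c1ccccc21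
F2 | step 8 | (1R,2S,5R)-menthyl (4aS)-4a-hydroxy-1,3,4,4a-tetrahydro-2H-pyrido[3,4-b]indole-2-carboxylate | CC(C)[C@@H]1CC[C@@H](C)C[C@H]1OC(=O)N1CC[C@]2(O)c3ccccc3N=C2C1
F3 | step 8 | (4aS,9aR)-N2-[(1R,2S,5R)-menthyloxycarbonyl]-N1′-SEM-7′-methoxy core | CC(C)[C@@H]1CC[C@@H](C)C[C@H]1OC(=O)N1CC[C@@]23Oc4cc(OC)c5n(COCC[Si](C)(C)C)ccc5c4[C@]2(C1)Nc1ccccc13
F4 | step 8 | (4aS,9aR)-N2-[(1R,2S,5R)-menthyloxycarbonyl]-7′-methoxy core (N1′–H) | CC(C)[C@@H]1CC[C@@H](C)C[C@H]1OC(=O)N1CC[C@@]23Oc4cc(OC)c5[nH]ccc5c4[C@]2(C1)Nc1ccccc13
F5 | step 12 | (4aS,9aR)-3′-formyl-N2-methyl-7′-methoxy core | COc1cc2c(c3c(C=O)c[nH]c13)[C@@]13CN(C)CC[C@]1(O2)c1ccccc1N3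
F6 | step 3 | 5-bromo-2-methoxy-4-(triisopropylsilyloxy)aniline | COc1cc(O[Si](C(C)C)(C(C)C)C(C)C)c(Br)cc1N
F7 | step 3 | 3-bromo-2-iodo-6-methoxy-4-(triisopropylsilyloxy)aniline | COc1cc(O[Si](C(C)C)(C(C)C)C(C)C)c(Br)c(I)c1N
F8 | step 3 | 3-bromo-2-[(E)-2-ethoxyvinyl]-6-methoxy-4-(triisopropylsilyloxy)aniline | CCO/C=C/c1c(N)c(OC)cc(O[Si](C(C)C)(C(C)C)C(C)C)c1Br
A1 | alternative 1 | 2-[2-(5-hydroxy-7-methoxy-1H-indol-4-yl)-1H-indol-3-yl]-N-methylethanamine | CNCCc1c(-c2c(O)cc(OC)c3[nH]ccc23)[nH]c2ccccc12
A2 | alternative 2 | 7-methoxy-1H-indol-5-ol | COc1cc(O)cc2cc[nH]c12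
A3 | alternative 3 | (4aS,9aR)-N2-(methoxycarbonyl) nitroarene core lacking ring F (methoxy and nitro on adjacent carbons of ring E) | COc1cc2c(cc1[N+](=O)[O-])[C@@]13CN(C(=O)OC)CC[C@]1(O2)c1ccccc1N3
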